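The benzene ring is disconnected, not the heterocycle. In the target, C8a=C4a is both the enol-ether alkene of a trans-2,3-dimethyl-2,3-dihydropyran-4-one and one edge of the arene, and the C5 and C7 oxygens are meta: the signature of a vinylketene–ynol ether benzannulation. Irradiating the enantiopure 6-diazoacetyl dihydropyranone with the chiral siloxyalkyne should, in one operation, close the carbocycle (C5–C6, C7–C8 and C4a–C5, after the Wolff shift has made C8–C8a) and set the free C5 phenol, the C6 side chain and a silyl-marked C7 oxygen in place. C2 and C3 come from an anti aldol unit, the side-chain centre from an Evans allylation.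

Key step: step 11

Remark (numbering): chroman numbering (O1, C2, C3, C4, C4a, C5–C8, C8a) is used for all bicyclic compounds and, by anticipation, for the atoms of the two annulation partners that become ring atoms.
Remark (structure): the alkyne-derived side chain of the annulation product is a (4R)-non-1-en-4-yl group (nine carbons); oxidative loss of its terminal CH2 gives the octanoic acid arm of the target.
Remark (bookkeeping): enolates, alkoxides and other conjugate bases made by deprotonating a numbered compound are treated as the reacting form of that compound; every other species that forms and reacts on in the flask has its own number.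

**Dihydropyranone diazoketone (steps 1–6)**

Step 1
Reactants: 1 methyl (R)-3-hydroxybutanoate
Product: 2 methyl (2R,3R)-3-hydroxy-2-methylbutanoate
Conditions: LiN(i-Pr)2 (2.2 equiv), THF, −78 → −20 °C; MeI, DMPU, −78 → 0 °C; aq. NH4Cl
Reagents that add atoms: iodomethane, CI
Why: Fráter–Seebach alkylation: the lithium-bridged alkoxide–enolate is methylated on the face away from the C3 methyl group, so the existing R carbinol centre sets the new C2 centre as R (anti isomer).

Step 2
Reactants: 2 methyl (2R,3R)-3-hydroxy-2-methylbutanoate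
Product: 3 methyl (2R,3R)-3-[(tert-butyldimethylsilyl)oxy]-2-methylbutanoate
Conditions: TBSCl, imidazole, DMF, rt
Reagents that add atoms: tert-butyldimethylsilyl chloride, CC(C)(C)[Si](C)(C)Cl
Why: Standard silyl ether formation masks the alcohol so that the later enolate steps cannot cause retro-aldol cleavage; no stereocentre is touched.

Step 3
Reactants: 3 methyl (2R,3R)-3-[(tert-butyldimethylsilyl)oxy]-2-methylbutanoate
Product: 5 (3R,4R)-4-[(tert-butyldimethylsilyl)oxy]-3-methylpentan-2-one, via Weinreb amide 4 (not isolated)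
Conditions: MeNH(OMe)·HCl, i-PrMgCl, THF, −20 °C; then MeMgBr, 0 °C; aq. NH4Cl
Reagents that add atoms: methylmagnesium bromide, C[Mg]Br (N,O-dimethylhydroxylamine hydrochloride, CNOC.Cl, adds atoms to intermediate 4 only)
Why: Weinreb ketone synthesis run in one pot: the magnesium amide turns the ester into the N-methoxy-N-methylamide, whose chelated adduct with MeMgBr stops at the ketone stage, and the α-centre is not enolised.

Step 4
Reactants: 5 (3R,4R)-4-[(tert-butyldimethylsilyl)oxy]-3-methylpentan-2-one; 6 methyl 2,2-dimethoxypropanoate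
Product: 7 (6R,7R)-7-[(tert-butyldimethylsilyl)oxy]-2,2-dimethoxy-6-methyloctane-3,5-dione
Conditions: LiN(SiMe3)2 (2.2 equiv), THF, −78 °C; then 6, −78 → −20 °C; aq. NH4Cl
Reagents that add atoms: none
Why: Crossed Claisen condensation: the kinetic methyl-side lithium enolate acylates the non-enolisable, inductively activated ketal ester and the product is stored as its diketonate, so the branched α-carbon is neither deprotonated nor able to eliminate the silyloxy group.

Step 5
Reactants: 7 (6R,7R)-7-[(tert-butyldimethylsilyl)oxy]-2,2-dimethoxy-6-methyloctane-3,5-dione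
Product: 10 (2R,3R)-6-acetyl-2,3-dimethyl-2,3-dihydro-4H-pyran-4-one, via hydroxy diketone 8 (not isolated), via ketal pyranone 9 (not isolated)
Conditions: TFA/H2O (9:1), 0 °C → rt
Reagents that add atoms: water, O
Why: Acid-mediated desilylation, cyclodehydration of the hydroxy 1,3-diketone to the 2,3-dihydro-4H-pyran-4-one and ketal hydrolysis occur in one pot; the C2–O bond is never broken and C3, should it enolise, returns to the favoured trans (diequatorial) arrangement.

Step 6
Reactants: 10 (2R,3R)-6-acetyl-2,3-dimethyl-2,3-dihydro-4H-pyran-4-one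
Product: 12 (2R,3R)-6-(2-diazoacetyl)-2,3-dimethyl-2,3-dihydro-4H-pyran-4-one, via trifluoroacetyl diketone 11 (not isolated)
Conditions: LiN(SiMe3)2, THF, −78 °C; CF3CO2CH2CF3, −78 °C; aq. HCl work-up, crude 11 used directly; then MsN3, Et3N, H2O (1 equiv), MeCN, rt
Reagents that add atoms: methanesulfonyl azide, CS(=O)(=O)N=[N+]=[N-] (2,2,2-trifluoroethyl trifluoroacetate, O=C(OCC(F)(F)F)C(F)(F)F, adds atoms to intermediate 11 only)
Why: Detrifluoroacetylative diazo transfer: kinetic enolisation of the acetyl methyl group, C-trifluoroacetylation and transfer of N2 from the sulfonyl azide with loss of the trifluoroacetyl group give the α'-diazo enone without an acid chloride or diazomethane, which could add as a dipole to the electron-poor ring alkene.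

**Siloxyalkyne (steps 7–10)**

Step 7
Reactants: 13 (S)-4-benzyl-1,3-oxazolidin-2-one; 14 heptanoyl chloride
Product: 15 (S)-4-benzyl-3-heptanoyl-1,3-oxazolidin-2-one
Conditions: n-BuLi, THF, −78 °C; then 14, −78 → 0 °C
Reagents that add atoms: none
Why: N-acylation of the lithiated oxazolidinone by the acid chloride (imide formation) leaves the auxiliary centre untouched.

Step 8
Reactants: 15 (S)-4-benzyl-3-heptanoyl-1,3-oxazolidin-2-one; 16 allyl bromide
Product: 17 (4S)-4-benzyl-3-[(2R)-2-(prop-2-en-1-yl)heptanoyl]-1,3-oxazolidin-2-one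
Conditions: NaN(SiMe3)2, THF, −78 °C; then 16, −78 → −40 °C
Reagents that add atoms: none
Why: Evans asymmetric alkylation: the chelated sodium Z-enolate is allylated on the face opposite the benzyl group of the S auxiliary, which sets the new α-centre as R.

Step 9
Reactants: 17 (4S)-4-benzyl-3-[(2R)-2-(prop-2-en-1-yl)heptanoyl]-1,3-oxazolidin-2-one
Product: 18 methyl (2R)-2-(prop-2-en-1-yl)heptanoate
Conditions: MeMgBr, MeOH, CH2Cl2, 0 °C → rt (MeOMgBr formed in situ); aq. NH4Cl
Reagents that add atoms: methanol, CO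
Why: Transesterification at the exocyclic imide carbonyl by methoxymagnesium bromide, a weakly basic nucleophile, releases the auxiliary without enolising the α-centre.

Step 10
Reactants: 18 methyl (2R)-2-(prop-2-en-1-yl)heptanoate
Product: 21 triisopropyl{[(3R)-3-(prop-2-en-1-yl)oct-1-yn-1-yl]oxy}silane, via lithium dibromoenolate 19 (not isolated), via lithium ynolate 20 (not isolated)
Conditions: CH2Br2, lithium 2,2,6,6-tetramethylpiperidide, THF, −78 °C; 18; LiN(SiMe3)2; n-BuLi, −78 °C → rt; then TIPSOTf, −78 → 0 °C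
Reagents that add atoms: dibromomethane, BrCBr; triisopropylsilyl trifluoromethanesulfonate, CC(C)[Si](OS(=O)(=O)C(F)(F)F)(C(C)C)C(C)C
Why: Kowalski ester homologation stopped at the ynolate: dibromomethyllithium adds to the ester, bromine–lithium exchange in the dibromoenolate triggers a retentive 1,2-shift of the branched alkyl group to give the ynolate, and the bulky silyl triflate reacts at oxygen; the stereocentre migrates with retention and is never deprotonated.

**Benzannulation (step 11)**

Step 11
Reactants: 12 (2R,3R)-6-(2-diazoacetyl)-2,3-dimethyl-2,3-dihydro-4H-pyran-4-one; 21 triisopropyl{[(3R)-3-(prop-2-en-1-yl)oct-1-yn-1-yl]oxy}silane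
Product: 26 (2R,3R)-5-hydroxy-2,3-dimethyl-6-[(4R)-non-1-en-4-yl]-7-[(triisopropylsilyl)oxy]-2,3-dihydro-4H-chromen-4-one, via vinylketene 22 (not isolated), via vinylcyclobutenone 23 (not isolated), via dienylketene 24 (not isolated), via cyclohexadienone 25 (not isolated)
Conditions: hν (300 nm, Pyrex), 21 (1.3 equiv), ClCH2CH2Cl, rt, until 12 is consumed; then 80 °C, dark
Reagents that add atoms: none
Why: Danheiser benzannulation in its photochemical Wolff form with a siloxyalkyne, a known cascade applied here to a dihydropyranone: loss of N2 and 1,2-shift of the pyranonyl group (making C8–C8a) give vinylketene 22, whose ketene C=C adds the electron-rich alkyne in a [2+2] cycloaddition (C5–C6 and C7–C8) to give 4-vinylcyclobutenone 23. Four-electron electrocyclic opening gives dienylketene 24, and the benzene ring is closed by a thermal six-electron disrotatory electrocyclisation that joins the ketene carbon to C4a (C4a–C5), after which dienone 25 enolises to the phenol. Regioselectivity, the one selectivity the step needs, follows from the polarisation of the ynol ether: its nucleophilic alkyl-bearing carbon attacks the ketene carbonyl carbon, so the side chain lands at C6 between the C5 hydroxyl and the C7 silyl ether and C8 keeps hydrogen. No stereocentre is created: C2 and C3 are remote (C3 can only epimerise towards the already favoured trans isomer) and the propargylic centre, never acidic, becomes the benzylic centre unchanged. The ring carbonyl sits trans to the ketenyl group across C4a=C8a and cannot intercept the ketene, and the hydrogen-bonded C5–OH/C4=O pair of the product both suppresses O-acylation by excess ketene and makes the chromanone photostable. Irradiation is stopped once 12 is consumed and the remaining cyclobutenone is converted in the dark, which limits excited-state enone chemistry with the terminal alkene.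

**Endgame (steps 12–17)**

Step 12
Reactants: 26 (2R,3R)-5-hydroxy-2,3-dimethyl-6-[(4R)-non-1-en-4-yl]-7-[(triisopropylsilyl)oxy]-2,3-dihydro-4H-chromen-4-one
Product: 27 (3R)-3-{(2R,3R)-5-hydroxy-2,3-dimethyl-4-oxo-7-[(triisopropylsilyl)oxy]-3,4-dihydro-2H-chromen-6-yl}octanal
Conditions: OsO4 (2 mol %), NaIO4, 2,6-lutidine, dioxane/H2O (3:1), rt
Reagents that add atoms: osmium tetroxide, O=[Os](=O)(=O)=O (oxygen donor, regenerated by the periodate); sodium periodate, [Na+].[O-]I(=O)(=O)=O
Why: Lemieux–Johnson oxidative cleavage: catalytic OsO4 dihydroxylates the only alkene and NaIO4 cleaves the diol to the aldehyde, while the acyl-deactivated, silylated phenol ring is left alone and the benzylic centre, β to the new carbonyl, cannot epimerise.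

Step 13
Reactants: 27 (3R)-3-{(2R,3R)-5-hydroxy-2,3-dimethyl-4-oxo-7-[(triisopropylsilyl)oxy]-3,4-dihydro-2H-chromen-6-yl}octanal
Product: 28 (3R)-3-{(2R,3R)-5-hydroxy-2,3-dimethyl-4-oxo-7-[(triisopropylsilyl)oxy]-3,4-dihydro-2H-chromen-6-yl}octanoic acid
Conditions: NaClO2, NaH2PO4, 2-methyl-2-butene (large excess), t-BuOH/H2O, 0 °C → rt
Reagents that add atoms: sodium chlorite, [Na+].[O-]Cl=O
Why: Pinnick oxidation converts the aldehyde into the acid while the alkene scavenger removes HOCl and so protects the one free ring position (C8) from chlorination.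

Step 14
Reactants: 28 (3R)-3-{(2R,3R)-5-hydroxy-2,3-dimethyl-4-oxo-7-[(triisopropylsilyl)oxy]-3,4-dihydro-2H-chromen-6-yl}octanoic acid
Product: 29 methyl (3R)-3-[(2R,3R)-5-hydroxy-7-methoxy-2,3-dimethyl-4-oxo-3,4-dihydro-2H-chromen-6-yl]octanoate
Conditions: CsF, MeI (2.3 equiv), DMF, 0 °C → rt
Reagents that add atoms: iodomethane, CI
Why: Fluoride-triggered desilylation followed by Williamson methylation of the C7 phenoxide and O-alkylation of the caesium carboxylate in one pot; the C5 phenol, hydrogen-bonded to the C4 carbonyl, is too weak a nucleophile to be methylated under these mild conditions.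

Step 15
Reactants: 29 methyl (3R)-3-[(2R,3R)-5-hydroxy-7-methoxy-2,3-dimethyl-4-oxo-3,4-dihydro-2H-chromen-6-yl]octanoate; 30 3-methylbut-2-en-1-ol
Product: 31 methyl (3R)-3-{(2R,3R)-7-methoxy-2,3-dimethyl-5-[(3-methylbut-2-en-1-yl)oxy]-4-oxo-3,4-dihydro-2H-chromen-6-yl}octanoate
Conditions: 30, PPh3, DIAD, THF, 0 °C → rt
Reagents that add atoms: none
Why: Mitsunobu etherification alkylates the chelated C5 phenol with the primary allylic alcohol under neutral conditions, so the chromanone is not exposed to a base that could open the ring or epimerise C3.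

Step 16
Reactants: 31 methyl (3R)-3-{(2R,3R)-7-methoxy-2,3-dimethyl-5-[(3-methylbut-2-en-1-yl)oxy]-4-oxo-3,4-dihydro-2H-chromen-6-yl}octanoate
Product: 34 methyl (3R)-3-[(2R,3R)-5-hydroxy-7-methoxy-2,3-dimethyl-8-(3-methylbut-2-en-1-yl)-4-oxo-3,4-dihydro-2H-chromen-6-yl]octanoate, via ortho dienone 32 (not isolated), via para dienone 33 (not isolated)
Conditions: Eu(fod)3 (10 mol %), NaHCO3, PhCl, 85 °C
Reagents that add atoms: none
Why: Para-Claisen (Claisen–Cope) rearrangement catalysed by the oxophilic europium chelate: a [3,3] shift places a 1,1-dimethylallyl group on the blocked ortho carbon C6, a Cope [3,3] shift carries it to C8 with the normal prenyl connectivity restored, and enolisation of C8–H regenerates the C5 phenol, with no stereocentre formed or touched.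

Step 17
Reactants: 34 methyl (3R)-3-[(2R,3R)-5-hydroxy-7-methoxy-2,3-dimethyl-8-(3-methylbut-2-en-1-yl)-4-oxo-3,4-dihydro-2H-chromen-6-yl]octanoate
Product: 35 (3R)-3-[(2R,3R)-5-hydroxy-7-methoxy-2,3-dimethyl-8-(3-methylbut-2-en-1-yl)-4-oxo-3,4-dihydro-2H-chromen-6-yl]octanoic acid
Conditions: Me3SnOH, ClCH2CH2Cl, 80 °C; then 1 M HCl
Reagents that add atoms: trimethyltin hydroxide, C[Sn](C)(C)O
Why: Ester hydrolysis by acyl transfer to trimethyltin hydroxide is essentially neutral, so retro-oxa-Michael opening of the chromanone, C3 epimerisation and damage to the prenyl group are avoided, and acidification frees the acid.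

**Compound list**

1 | methyl (R)-3-hydroxybutanoate | O[C@H](C)CC(=O)OC | starting material
2 | methyl (2R,3R)-3-hydroxy-2-methylbutanoate | O[C@H](C)[C@@H](C)C(=O)OC | intermediate
3 | methyl (2R,3R)-3-[(tert-butyldimethylsilyl)oxy]-2-methylbutanoate | CC(C)(C)[Si](C)(C)O[C@H](C)[C@@H](C)C(=O)OC | intermediate
4 | (2R,3R)-3-[(tert-butyldimethylsilyl)oxy]-N-methoxy-N,2-dimethylbutanamide (Weinreb amide) | CC(C)(C)[Si](C)(C)O[C@H](C)[C@@H](C)C(=O)N(C)OC | intermediate (not isolated)
5 | (3R,4R)-4-[(tert-butyldimethylsilyl)oxy]-3-methylpentan-2-one | CC(C)(C)[Si](C)(C)O[C@H](C)[C@@H](C)C(C)=O | intermediate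
6 | methyl 2,2-dimethoxypropanoate | COC(=O)C(C)(OC)OC | starting material
7 | (6R,7R)-7-[(tert-butyldimethylsilyl)oxy]-2,2-dimethoxy-6-methyloctane-3,5-dione (largely enolised) | CC(C)(C)[Si](C)(C)O[C@H](C)[C@@H](C)C(=O)CC(=O)C(C)(OC)OC | intermediate
8 | (6R,7R)-7-hydroxy-2,2-dimethoxy-6-methyloctane-3,5-dione (hydroxy diketone) | O[C@H](C)[C@@H](C)C(=O)CC(=O)C(C)(OC)OC | intermediate (not isolated)
9 | (2R,3R)-6-(1,1-dimethoxyethyl)-2,3-dimethyl-2,3-dihydro-4H-pyran-4-one (ketal pyranone) | O1[C@H](C)[C@@H](C)C(=O)C=C1C(C)(OC)OC | intermediate (not isolated)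
10 | (2R,3R)-6-acetyl-2,3-dimethyl-2,3-dihydro-4H-pyran-4-one | O1[C@H](C)[C@@H](C)C(=O)C=C1C(C)=O | intermediate
11 | 1-[(2R,3R)-2,3-dimethyl-4-oxo-3,4-dihydro-2H-pyran-6-yl]-4,4,4-trifluorobutane-1,3-dione (trifluoroacetyl diketone) | O1[C@H](C)[C@@H](C)C(=O)C=C1C(=O)CC(=O)C(F)(F)F | intermediate (not isolated)
12 | (2R,3R)-6-(2-diazoacetyl)-2,3-dimethyl-2,3-dihydro-4H-pyran-4-one | O1[C@H](C)[C@@H](C)C(=O)C=C1C(=O)C=[N+]=[N-] | intermediate
13 | (S)-4-benzyl-1,3-oxazolidin-2-one | O=C1N[C@@H](Cc2ccccc2)CO1 | starting material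
14 | heptanoyl chloride | CCCCCCC(=O)Cl | starting material
15 | (S)-4-benzyl-3-heptanoyl-1,3-oxazolidin-2-one | CCCCCCC(=O)N1[C@@H](Cc2ccccc2)COC1=O | intermediate
16 | allyl bromide (3-bromoprop-1-ene) | C=CCBr | starting material
17 | (4S)-4-benzyl-3-[(2R)-2-(prop-2-en-1-yl)heptanoyl]-1,3-oxazolidin-2-one | CCCCC[C@H](CC=C)C(=O)N1[C@@H](Cc2ccccc2)COC1=O | intermediate
18 | methyl (2R)-2-(prop-2-en-1-yl)heptanoate | CCCCC[C@H](CC=C)C(=O)OC | intermediate
19 | lithium (3R)-1,1-dibromo-3-(prop-2-en-1-yl)oct-1-en-2-olate (lithium dibromoenolate) | CCCCC[C@H](CC=C)C(O[Li])=C(Br)Br | intermediate (not isolated)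
20 | lithium (3R)-3-(prop-2-en-1-yl)oct-1-yn-1-olate (lithium ynolate) | CCCCC[C@H](CC=C)C#CO[Li] | intermediate (not isolated)
21 | triisopropyl{[(3R)-3-(prop-2-en-1-yl)oct-1-yn-1-yl]oxy}silane | CCCCC[C@H](CC=C)C#CO[Si](C(C)C)(C(C)C)C(C)C | intermediate
22 | (2R,3R)-2,3-dimethyl-6-(2-oxoethenyl)-2,3-dihydro-4H-pyran-4-one (vinylketene) | O1[C@H](C)[C@@H](C)C(=O)C=C1C=C=O | intermediate (not isolated)
23 | (2R,3R)-2,3-dimethyl-6-{3-[(4R)-non-1-en-4-yl]-4-oxo-2-[(triisopropylsilyl)oxy]cyclobut-2-en-1-yl}-2,3-dihydro-4H-pyran-4-one (vinylcyclobutenone, both epimers at the ring CH) | O1[C@H](C)[C@@H](C)C(=O)C=C1C2C(=O)C([C@H](CCCCC)CC=C)=C2O[Si](C(C)C)(C(C)C)C(C)C | intermediate (not isolated)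
24 | (2R,3R)-2,3-dimethyl-6-{3-[(4R)-non-1-en-4-yl]-4-oxo-2-[(triisopropylsilyl)oxy]buta-1,3-dien-1-yl}-2,3-dihydro-4H-pyran-4-one (dienylketene) | O1[C@H](C)[C@@H](C)C(=O)C=C1C=C(O[Si](C(C)C)(C(C)C)C(C)C)C([C@H](CCCCC)CC=C)=C=O | intermediate (not isolated)
25 | (2R,3R)-2,3-dimethyl-6-[(4R)-non-1-en-4-yl]-7-[(triisopropylsilyl)oxy]-2,3-dihydro-4H-chromene-4,5(4aH)-dione (cyclohexadienone, C4a unassigned) | O1[C@H](C)[C@@H](C)C(=O)C2C1=CC(O[Si](C(C)C)(C(C)C)C(C)C)=C([C@H](CCCCC)CC=C)C2=O | intermediate (not isolated)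
26 | (2R,3R)-5-hydroxy-2,3-dimethyl-6-[(4R)-non-1-en-4-yl]-7-[(triisopropylsilyl)oxy]-2,3-dihydro-4H-chromen-4-one | CCCCC[C@H](CC=C)c1c(O)c2c(cc1O[Si](C(C)C)(C(C)C)C(C)C)O[C@H](C)[C@@H](C)C2=O | intermediate
27 | (3R)-3-{(2R,3R)-5-hydroxy-2,3-dimethyl-4-oxo-7-[(triisopropylsilyl)oxy]-3,4-dihydro-2H-chromen-6-yl}octanal | CCCCC[C@H](CC=O)c1c(O)c2c(cc1O[Si](C(C)C)(C(C)C)C(C)C)O[C@H](C)[C@@H](C)C2=O | intermediate
28 | (3R)-3-{(2R,3R)-5-hydroxy-2,3-dimethyl-4-oxo-7-[(triisopropylsilyl)oxy]-3,4-dihydro-2H-chromen-6-yl}octanoic acid | CCCCC[C@H](CC(=O)O)c1c(O)c2c(cc1O[Si](C(C)C)(C(C)C)C(C)C)O[C@H](C)[C@@H](C)C2=O | intermediate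
29 | methyl (3R)-3-[(2R,3R)-5-hydroxy-7-methoxy-2,3-dimethyl-4-oxo-3,4-dihydro-2H-chromen-6-yl]octanoate | CCCCC[C@H](CC(=O)OC)c1c(O)c2c(cc1OC)O[C@H](C)[C@@H](C)C2=O | intermediate
30 | 3-methylbut-2-en-1-ol | CC(C)=CCO | starting material
31 | methyl (3R)-3-{(2R,3R)-7-methoxy-2,3-dimethyl-5-[(3-methylbut-2-en-1-yl)oxy]-4-oxo-3,4-dihydro-2H-chromen-6-yl}octanoate | CCCCC[C@H](CC(=O)OC)c1c(OCC=C(C)C)c2c(cc1OC)O[C@H](C)[C@@H](C)C2=O | intermediate
32 | methyl (3R)-3-[(2R,3R)-7-methoxy-2,3-dimethyl-6-(2-methylbut-3-en-2-yl)-4,5-dioxo-3,4,5,6-tetrahydro-2H-chromen-6-yl]octanoate (ortho dienone, C6 unassigned) | CCCCC[C@H](CC(=O)OC)C1(C(C)(C)C=C)C(=O)C2=C(C=C1OC)O[C@H](C)[C@@H](C)C2=O | intermediate (not isolated)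
33 | methyl (3R)-3-[(2R,3R)-7-methoxy-2,3-dimethyl-8-(3-methylbut-2-en-1-yl)-4,5-dioxo-3,4,5,8-tetrahydro-2H-chromen-6-yl]octanoate (para dienone, C8 unassigned) | CCCCC[C@H](CC(=O)OC)C1=C(OC)C(CC=C(C)C)C(O[C@H](C)[C@@H](C)C2=O)=C2C1=O | intermediate (not isolated)
34 | methyl (3R)-3-[(2R,3R)-5-hydroxy-7-methoxy-2,3-dimethyl-8-(3-methylbut-2-en-1-yl)-4-oxo-3,4-dihydro-2H-chromen-6-yl]octanoate | CCCCC[C@H](CC(=O)OC)c1c(O)c2c(c(CC=C(C)C)c1OC)O[C@H](C)[C@@H](C)C2=O | intermediate
35 | (3R)-3-[(2R,3R)-5-hydroxy-7-methoxy-2,3-dimethyl-8-(3-methylbut-2-en-1-yl)-4-oxo-3,4-dihydro-2H-chromen-6-yl]octanoic acid | CCCCC[C@H](CC(=O)O)c1c(O)c2c(c(CC=C(C)C)c1OC)O[C@H](C)[C@@H](C)C2=O | target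

**Step count and risks**

Total step count: 17. Longest linear sequence: 13 steps (steps 1–6, 11, 12–17, from 1).

Steps most likely to fail, in order:

1. Step 11. The photogenerated vinylketene may be intercepted inefficiently by the branched siloxyalkyne, so that ketene dimerisation or capture by adventitious water takes over. Excited-state reactions of the dihydropyranone enone (cycloaddition to the alkene or alkyne of 21) and an incomplete cyclobutenone-to-phenol conversion are further risks. The fallback keeps the same ring construction but makes the ketene in the dark. Setting out from 12, a Wolff rearrangement run without the alkyne (PhCO2Ag, Et3N, THF/H2O) should give the homologous acid 2-[(2R,3R)-2,3-dimethyl-4-oxo-3,4-dihydro-2H-pyran-6-yl]acetic acid F1. 1-Chloro-N,N,2-trimethylprop-1-en-1-amine should convert it into 2-[(2R,3R)-2,3-dimethyl-4-oxo-3,4-dihydro-2H-pyran-6-yl]acetyl chloride F2. Slow addition of Et3N to F2 and 21 in toluene (0 °C → rt) then generates vinylketene 22 by dehydrochlorination, the thermal [2+2] gives 23, and heating at 80–110 °C takes it on to 26, where the route is rejoined.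

2. Step 16 (with its feeder step 15). The allylic ether may ionise and shed the prenyl group, or the rearrangement may stall at or be diverted from the congested C6-quaternary dienone; O-alkylation of the hindered, chelated phenol in step 15 may also remain incomplete. The fallback installs the prenyl group by cross-coupling and bypasses both steps. Setting out from 29, NBS in MeCN at 0 °C should brominate C8, the only unsubstituted ring carbon, to give methyl (3R)-3-[(2R,3R)-8-bromo-5-hydroxy-7-methoxy-2,3-dimethyl-4-oxo-3,4-dihydro-2H-chromen-6-yl]octanoate F3. Stille coupling of F3 with tributyl(3-methylbut-2-en-1-yl)stannane (Pd(PPh3)4, DMF, 90 °C) should deliver the linear prenyl group and rejoin the route at 34.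

3. Step 6. Enolisation may not be confined to the acetyl methyl group: deprotonation at the ring α'-carbon or conjugate self-addition of the enolate would lead to mis-acylation and erosion of the C3 configuration. The fallback makes the diazoketone by classical acylation of diazomethane, with no pyranone enolate. Setting out from 5, Claisen condensation of its kinetic lithium enolate with di-tert-butyl oxalate should give tert-butyl (5R,6R)-6-[(tert-butyldimethylsilyl)oxy]-5-methyl-2,4-dioxoheptanoate F4. TFA/H2O should remove the silyl and tert-butyl groups and cyclodehydrate to (2R,3R)-2,3-dimethyl-4-oxo-3,4-dihydro-2H-pyran-6-carboxylic acid F5. 1-Chloro-N,N,2-trimethylprop-1-en-1-amine should then give (2R,3R)-2,3-dimethyl-4-oxo-3,4-dihydro-2H-pyran-6-carbonyl chloride F6. Adding F6 to excess ethereal diazomethane at −20 °C should give 12, where the route is rejoined.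

Further compounds
F1 | step 11 | 2-[(2R,3R)-2,3-dimethyl-4-oxo-3,4-dihydro-2H-pyran-6-yl]acetic acid | O1[C@H](C)[C@@H](C)C(=O)C=C1CC(=O)O
F2 | step 11 | 2-[(2R,3R)-2,3-dimethyl-4-oxo-3,4-dihydro-2H-pyran-6-yl]acetyl chloride | O1[C@H](C)[C@@H](C)C(=O)C=C1CC(=O)Cl
F3 | step 16 | methyl (3R)-3-[(2R,3R)-8-bromo-5-hydroxy-7-methoxy-2,3-dimethyl-4-oxo-3,4-dihydro-2H-chromen-6-yl]octanoate | CCCCC[C@H](CC(=O)OC)c1c(O)c2c(c(Br)c1OC)O[C@H](C)[C@@H](C)C2=O
F4 | step 6 | tert-butyl (5R,6R)-6-[(tert-butyldimethylsilyl)oxy]-5-methyl-2,4-dioxoheptanoate | CC(C)(C)[Si](C)(C)O[C@H](C)[C@@H](C)C(=O)CC(=O)C(=O)OC(C)(C)C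
F5 | step 6 | (2R,3R)-2,3-dimethyl-4-oxo-3,4-dihydro-2H-pyran-6-carboxylic acid | O1[C@H](C)[C@@H](C)C(=O)C=C1C(=O)O
F6 | step 6 | (2R,3R)-2,3-dimethyl-4-oxo-3,4-dihydro-2H-pyran-6-carbonyl chloride | O1[C@H](C)[C@@H](C)C(=O)C=C1C(=O)Cl
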